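**Assumption:** the SMILES is read as (3R,5R,9S,10R,13S)-3-hydroxylabd-7-en-15-yl (2R)-2-methylbutanoate (3α-OH axial, 5α-H, 9α-H, 10β-CH3; labdane numbering is used for all bicyclic compounds, C17 being the methyl on C8), and (R)-2-methylbutanoic acid and 5-chloropent-1-yne are taken as catalogue compounds.

## Retrosynthetic overview

1. Target ⇒ (13S)-labd-7-ene-3α,15-diol + (R)-2-methylbutanoic acid (selective acylation of the primary C15 hydroxyl).
2. C7=C8 with C17 ⇒ Shapiro methylation of a 17-nor-8-ketone; 3α-OH ⇒ equatorial hydride attack on a 3-ketone; 4,4-dimethyl and 5α-H ⇒ reductive methylation of a ring A enone.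
3. Ring B ⇒ oxidative 1,2-shift ring expansion of an alkylidene hydrindenone (C10 migrates from C8 to C9), which delivers C8 as a dimethyl ketal and C9 with its side chain.
4. Alkylidene hydrindenone ⇒ Wittig union of the (S)-4-methyl Hajos–Parrish-type enedione (2-methylcyclopentane-1,3-dione + ethyl vinyl ketone) with a C7 phosphonium salt (5-chloropent-1-yne + methyl + formaldehyde; C13 by asymmetric hydrogenation).
5. Ring order: the five-membered ring is bought, ring A is closed by aldol condensation, and ring B arises by expansion of the five-membered ring.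

## Route

**Step 1**
Reactants: 1 5-chloropent-1-yne
Product: 4 (E)-6-chloro-3-methylhex-2-en-1-ol, via alkenylalane 2 (not isolated), via lithium alanate 3 (not isolated)
Conditions: Me3Al (2 equiv), Cp2ZrCl2 (25 mol%), CH2Cl2, 0 °C to rt; evaporate; n-BuLi (1 equiv), THF/hexane, 0 °C; (CH2O)n, rt; aq. HCl
Reagents that add atoms: trimethylaluminium C[Al](C)C; formaldehyde (from paraformaldehyde) C=O
Why: Zirconium-catalysed Negishi carboalumination adds methyl and aluminium syn across the terminal alkyne with aluminium at the terminus, and the alkenylalanate is hydroxymethylated with retention, so only the (E)-trisubstituted allylic alcohol forms.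

**Step 2**
Reactants: 4 (E)-6-chloro-3-methylhex-2-en-1-ol
Product: 5 (S)-6-chloro-3-methylhexan-1-ol
Conditions: H2 (50 atm), Ru(OAc)2[(R)-BINAP] (0.5 mol%), MeOH, 25 °C
Reagents that add atoms: none
Why: Noyori hydroxyl-directed asymmetric hydrogenation of an (E)-allylic alcohol, in which the divalent ruthenium (R)-BINAP catalyst sets the methyl-bearing centre (future C13) as S, as in geraniol to (S)-citronellol, while the alkyl chloride is inert.

**Step 3**
Reactants: 5 (S)-6-chloro-3-methylhexan-1-ol
Product: 6 [(4S)-6-hydroxy-4-methylhexyl]triphenylphosphonium iodide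
Conditions: PPh3 (1.2 equiv), NaI (1.2 equiv), MeCN, reflux
Reagents that add atoms: triphenylphosphine c1ccc(cc1)P(c1ccccc1)c1ccccc1; sodium iodide [Na+].[I-]
Why: Finkelstein exchange followed by SN2 quaternisation of the phosphine by the primary iodide, with the remote stereocentre untouched.

**Step 4**
Reactants: 7 2-methylcyclopentane-1,3-dione; 8 pent-1-en-3-one (ethyl vinyl ketone)
Product: 10 (7aS)-4,7a-dimethyl-2,3,7,7a-tetrahydro-1H-indene-1,5(6H)-dione, via triketone 9 (not isolated)
Conditions: H2O, AcOH (cat.), 70 °C; concentrate; (S)-phenylalanine (1 equiv), 1 M HClO4 (0.5 equiv), MeCN, reflux; one recrystallisation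
Reagents that add atoms: none
Why: Michael addition followed by the Hajos–Parrish–Eder–Sauer–Wiechert enamine aldol condensation, in which the (S)-amino acid selects one of the two enantiotopic ring carbonyls, closing ring A and setting the quaternary methyl centre (future C10, 10β-CH3) as S.

**Step 5**
Reactants: 10 (7aS)-4,7a-dimethyl-2,3,7,7a-tetrahydro-1H-indene-1,5(6H)-dione; 6 [(4S)-6-hydroxy-4-methylhexyl]triphenylphosphonium iodide
Product: 12 (7aR)-1-[(Z,4S)-6-hydroxy-4-methylhexylidene]-4,7a-dimethyl-1,2,3,6,7,7a-hexahydro-5H-inden-5-one, via oxido ylide 11 (not isolated)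
Conditions: 6 (2.2 equiv), KN(SiMe3)2 (4.4 equiv), THF, 0 °C; then 10, 0 °C to reflux; 1 M HCl work-up
Reagents that add atoms: none
Why: Wittig olefination that is selective for the saturated cyclopentanone because the conjugated ring A carbonyl is much less electrophilic; the Z isomer is expected to predominate, but the geometry is irrelevant because C9 is reset in step 8.

**Step 6 (key step)**
Reactants: 12 (7aR)-1-[(Z,4S)-6-hydroxy-4-methylhexylidene]-4,7a-dimethyl-1,2,3,6,7,7a-hexahydro-5H-inden-5-one
Product: 13 (13S)-15-hydroxy-8,8-dimethoxy-17,19-dinorlabd-4-en-3-one (10β-CH3; C9 epimer mixture)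
Conditions: PhI(OH)OTs (1.15 equiv), MeOH, 3 Å MS, −20 to 0 °C; Et3N
Reagents that add atoms: methanol CO
Why: Proposed new method: trivalent-iodine oxidative ring expansion of a non-benzylic alkylidenecyclopentane with migration of a quaternary ring carbon, in which PhI(OH)OTs attacks the electron-rich exocyclic alkene (the enone alkene is electron-poor) with iodine on the less substituted C9, methanol opens the iodonium at the tertiary ring carbon C8, and the β-methoxyalkyl-λ3-iodane then expels iodobenzene (direct substitution at C9 is blocked by its fully substituted neighbour) with antiperiplanar 1,2-shift of the more electron-rich C8–C10 bond to C9, pushed by the methoxy lone pair, so that ring B and the C9–C10 bond form and the oxocarbenium ion is trapped by methanol as the ketal that masks C8; the closest known reaction types are the PhI(OH)OTs- and Tl(NO3)3-mediated semipinacol-type ring expansions of methylenecyclobutanes and benzo-fused alkylidenecycloalkanes.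

**Step 7**
Reactants: 13 (13S)-15-hydroxy-8,8-dimethoxy-17,19-dinorlabd-4-en-3-one
Product: 15 (5α,13S)-15-hydroxy-8,8-dimethoxy-17-norlabdan-3-one (C9 epimer mixture), via dilithium enolate 14 (not isolated)
Conditions: Li (2.5 equiv), NH3(l), THF, −78 °C; isoprene; MeI (5 equiv), −78 to −33 °C; NH4Cl
Reagents that add atoms: iodomethane CI
Why: Birch-type dissolving-metal reduction with axial protonation of C5 anti to the C10 methyl (trans-decalin, 5α-H; the side-chain hydroxyl is the proton donor) gives the regiodefined C3 enolate, which is C-methylated at C4 to complete the gem-dimethyl group while the ketal protects C8.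

**Step 8**
Reactants: 15 (5α,13S)-15-hydroxy-8,8-dimethoxy-17-norlabdan-3-one
Product: 17 (13S)-3α,15-dihydroxy-17-norlabdan-8-one (5α-H, 9α-H), via hydroxy ketal 16 (not isolated)
Conditions: LiBH(s-Bu)3 (2.5 equiv), THF, −78 to −20 °C; then 2 M HCl, THF, 40 °C
Reagents that add atoms: water O
Why: Selectride-type reduction in which the bulky hydride attacks the hindered C3 ketone equatorially to give the axial 3α-alcohol, followed by acid hydrolysis of the dimethyl ketal, during which C9 equilibrates through the enol to the equatorial side chain (9α-H).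

**Step 9**
Reactants: 17 (13S)-3α,15-dihydroxy-17-norlabdan-8-one
Product: 18 (13S)-3α,15-dihydroxy-17-norlabdan-8-one 2,4,6-triisopropylbenzenesulfonylhydrazone
Conditions: 2,4,6-(i-Pr)3C6H2SO2NHNH2 (1.2 equiv), HCl (cat.), MeOH, rt
Reagents that add atoms: 2,4,6-triisopropylbenzenesulfonohydrazide CC(C)c1cc(C(C)C)c(S(=O)(=O)NN)c(C(C)C)c1
Why: Acid-catalysed hydrazone condensation at the only ketone, with C9 already in its thermodynamic configuration.

**Step 10**
Reactants: 18 (13S)-3α,15-dihydroxy-17-norlabdan-8-one 2,4,6-triisopropylbenzenesulfonylhydrazone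
Product: 20 (13S)-labd-7-ene-3α,15-diol, via vinyllithium 19 (not isolated)
Conditions: n-BuLi (4.5 equiv), TMEDA, THF, −78 to 0 °C; then MeI (1.5 equiv), −78 °C to rt; NH4Cl
Reagents that add atoms: iodomethane CI
Why: Shapiro reaction in which deprotonation at the less hindered α-CH2 (C7) and loss of sulfinate and N2 give the C8 vinyllithium with the double bond fixed at C7–C8, and methylation installs C17 while the two hydroxyls ride through as lithium alkoxides.

**Step 11**
Reactants: 20 (13S)-labd-7-ene-3α,15-diol; 21 (R)-2-methylbutanoic acid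
Product: 22 (3R,5R,9S,10R,13S)-3-hydroxylabd-7-en-15-yl (2R)-2-methylbutanoate
Conditions: 21 (1.05 equiv), i-PrN=C=N-i-Pr (1.1 equiv), DMAP (5 mol%), CH2Cl2, 0 °C
Reagents that add atoms: none
Why: Steglich esterification in which the primary C15 hydroxyl acylates far faster than the axial neopentyl 3α-hydroxyl, and the cold, weakly basic conditions preserve the α-stereocentre of the acid.

## Compound list

1 | 5-chloropent-1-yne | ClCCCC#C | starting material
2 | (E)-(5-chloro-2-methylpent-1-en-1-yl)dimethylalane (not isolated) | C[Al](C)/C=C(\C)CCCCl | intermediate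
3 | lithium butyl[(E)-5-chloro-2-methylpent-1-en-1-yl]dimethylaluminate (not isolated) | [Li+].CCCC[Al-](C)(C)/C=C(\C)CCCCl | intermediate
4 | (E)-6-chloro-3-methylhex-2-en-1-ol | OC/C=C(\C)CCCCl | intermediate
5 | (S)-6-chloro-3-methylhexan-1-ol | OCC[C@@H](C)CCCCl | intermediate
6 | [(4S)-6-hydroxy-4-methylhexyl]triphenylphosphonium iodide | [I-].OCC[C@@H](C)CCC[P+](c1ccccc1)(c1ccccc1)c1ccccc1 | intermediate
7 | 2-methylcyclopentane-1,3-dione | CC1C(=O)CCC1=O | starting material
8 | pent-1-en-3-one (ethyl vinyl ketone) | CCC(=O)C=C | starting material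
9 | 2-methyl-2-(3-oxopentyl)cyclopentane-1,3-dione (not isolated) | CCC(=O)CCC1(C)C(=O)CCC1=O | intermediate
10 | (7aS)-4,7a-dimethyl-2,3,7,7a-tetrahydro-1H-indene-1,5(6H)-dione | O=C1CCC2=C(C)C(=O)CC[C@]12C | intermediate
11 | potassium (4S)-4-methyl-6-(triphenylphosphoranylidene)hexan-1-olate (oxido ylide, not isolated) | [K+].[O-]CC[C@@H](C)CCC=P(c1ccccc1)(c1ccccc1)c1ccccc1 | intermediate
12 | (7aR)-1-[(Z,4S)-6-hydroxy-4-methylhexylidene]-4,7a-dimethyl-1,2,3,6,7,7a-hexahydro-5H-inden-5-one (Z isomer drawn; same spatial arrangement at the quaternary carbon as in 10) | OCC[C@@H](C)CC/C=C1/CCC2=C(C)C(=O)CC[C@]12C | intermediate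
13 | (13S)-15-hydroxy-8,8-dimethoxy-17,19-dinorlabd-4-en-3-one (10β-CH3; C9 epimer mixture, C9 left undefined) | OCC[C@@H](C)CCC1C(OC)(OC)CCC2=C(C)C(=O)CC[C@]12C | intermediate
14 | dilithium C3-enolate C15-alkoxide of (5α,13S)-15-hydroxy-8,8-dimethoxy-17,19-dinorlabdan-3-one (C9 epimers; not isolated) | [Li+].[Li+].[O-]CC[C@@H](C)CCC1C(OC)(OC)CC[C@H]2C(C)=C([O-])CC[C@]12C | intermediate
15 | (5α,13S)-15-hydroxy-8,8-dimethoxy-17-norlabdan-3-one (10β-CH3; C9 epimer mixture) | OCC[C@@H](C)CCC1C(OC)(OC)CC[C@H]2C(C)(C)C(=O)CC[C@]12C | intermediate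
16 | (3α,5α,13S)-8,8-dimethoxy-17-norlabdane-3,15-diol (C9 epimers; not isolated) | OCC[C@@H](C)CCC1C(OC)(OC)CC[C@H]2C(C)(C)[C@H](O)CC[C@]12C | intermediate
17 | (13S)-3α,15-dihydroxy-17-norlabdan-8-one (5α-H, 9α-H, 10β-CH3) | OCC[C@@H](C)CC[C@H]1C(=O)CC[C@H]2C(C)(C)[C@H](O)CC[C@]12C | intermediate
18 | (13S)-3α,15-dihydroxy-17-norlabdan-8-one 2,4,6-triisopropylbenzenesulfonylhydrazone | OCC[C@@H](C)CC[C@H]1C(=NNS(=O)(=O)c3c(C(C)C)cc(C(C)C)cc3C(C)C)CC[C@H]2C(C)(C)[C@H](O)CC[C@]12C | intermediate
19 | trilithium 8-lithio-17-norlabd-7-ene-3α,15-diolate (not isolated) | [Li]OCC[C@@H](C)CC[C@H]1C([Li])=CC[C@H]2C(C)(C)[C@H](O[Li])CC[C@]12C | intermediate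
20 | (13S)-labd-7-ene-3α,15-diol | OCC[C@@H](C)CC[C@H]1C(C)=CC[C@H]2C(C)(C)[C@H](O)CC[C@]12C | intermediate
21 | (R)-2-methylbutanoic acid | CC[C@@H](C)C(=O)O | starting material
22 | (3R,5R,9S,10R,13S)-3-hydroxylabd-7-en-15-yl (2R)-2-methylbutanoate | CC[C@@H](C)C(=O)OCC[C@@H](C)CC[C@H]1C(C)=CC[C@H]2C(C)(C)[C@H](O)CC[C@]12C | target

## Step count and risks

Total steps: 11. Longest linear sequence: 10 (steps 1, 2, 3, 5, 6, 7, 8, 9, 10, 11).

Steps most likely to fail:

**Step 6 (the proposed ring expansion).** The iodane could be intercepted as a 1,2-dimethoxy adduct, C7 could migrate in place of C10, or the ketal could be lost to the ketone. The fallback uses known chemistry, sets out from 12 and comes back at 13. NBS in aqueous THF converts the exocyclic alkene into the bromohydrin F1 (bromine on C9, hydroxyl on C8). AgBF4 with CaCO3 in aqueous acetone then drives the classical silver-assisted semipinacol ring expansion to the enone ketone F2. MeOH, HC(OMe)3 and catalytic TsOH ketalise only the saturated C8 carbonyl of F2 and give 13.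

**Step 5 (chemoselective Wittig on the enedione).** γ-Deprotonation of the enone consumes ylide, and the neopentyl cyclopentanone reacts slowly. The fallback sets out from 10 and comes back at 12. Pyrrolidine in MeOH converts only the ring A enone into the pyrrolidine dienamine F3. Wittig reaction of F3 with 1.3 equiv of ylide 11 gives the alkylidene dienamine F4. Buffered aqueous AcOH/NaOAc hydrolysis of F4 releases 12.

**Step 10 (Shapiro methylation with two free alkoxides).** Protonation of the vinyllithium (giving the C8–H alkene) or O-methylation could erode the yield. The fallback sets out from 17 and comes back at 20. t-BuMe2SiOTf with 2,6-lutidine at −78 °C gives the bis(silyl ether) ketone F5. KN(SiMe3)2 then PhNTf2 at −78 °C gives the kinetic C7–C8 enol triflate F6. MeMgBr with Fe(acac)3 (5 mol%, trivalent iron precatalyst) in THF/NMP gives the bis(silyl ether) alkene F7. Bu4NF in THF at 50 °C returns 20.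

## Further compounds

F1 | step 6 | 1-(1-bromo-6-hydroxy-4-methylhexyl)-1-hydroxy-4,7a-dimethyl-1,2,3,6,7,7a-hexahydro-5H-inden-5-one (bromohydrin of 12; C8 and C9 diastereomers) | OCC[C@@H](C)CCC(Br)C1(O)CCC2=C(C)C(=O)CC[C@]12C
F2 | step 6 | (13S)-15-hydroxy-17,19-dinorlabd-4-ene-3,8-dione (C9 epimers) | OCC[C@@H](C)CCC1C(=O)CCC2=C(C)C(=O)CC[C@]12C
F3 | step 5 | (7aS)-4,7a-dimethyl-5-(pyrrolidin-1-yl)-2,6,7,7a-tetrahydro-1H-inden-1-one | O=C1CC=C2C(C)=C(N3CCCC3)CC[C@]12C
F4 | step 5 | (3S)-6-[4,7a-dimethyl-5-(pyrrolidin-1-yl)-2,6,7,7a-tetrahydro-1H-inden-1-ylidene]-3-methylhexan-1-ol (Z isomer drawn) | OCC[C@@H](C)CC/C=C1/CC=C2C(C)=C(N3CCCC3)CC[C@]12C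
F5 | step 10 | (13S)-3α,15-bis(tert-butyldimethylsilyloxy)-17-norlabdan-8-one | CC(C)(C)[Si](C)(C)OCC[C@@H](C)CC[C@H]1C(=O)CC[C@H]2C(C)(C)[C@H](O[Si](C)(C)C(C)(C)C)CC[C@]12C
F6 | step 10 | (13S)-3α,15-bis(tert-butyldimethylsilyloxy)-17-norlabd-7-en-8-yl trifluoromethanesulfonate | CC(C)(C)[Si](C)(C)OCC[C@@H](C)CC[C@H]1C(OS(=O)(=O)C(F)(F)F)=CC[C@H]2C(C)(C)[C@H](O[Si](C)(C)C(C)(C)C)CC[C@]12C
F7 | step 10 | (13S)-3α,15-bis(tert-butyldimethylsilyloxy)labd-7-ene | CC(C)(C)[Si](C)(C)OCC[C@@H](C)CC[C@H]1C(C)=CC[C@H]2C(C)(C)[C@H](O[Si](C)(C)C(C)(C)C)CC[C@]12C
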